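**Remarks on the chemistry**

- Ring A is written in the tautomer of the given SMILES. The β-triketone tautomers interconvert without touching the quaternary carbon, and the descriptor S refers to this tautomer.
- The (R,R) phase-transfer catalyst is assumed to give (R)-5. If the sense of induction is the opposite, the (S,S) catalyst is used and nothing else changes.
- Atom labels. Ring A: C1 (C=O), C2 (carries the bridge CH2), C3 (C–OH), C4 (quaternary, CH3 and prenyl), C5 (C–OH), C6 (carries isobutyryl). Ring system B (2H-chromene): O1, C2 (gem-dimethyl), C3=C4, C4a, C5 (OH), C6 (bridge), C7 (OH), C8 (isobutyryl), C8a.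

## The problem

The target joins two acylphloroglucinol-derived halves through one CH2 group: ring A, a dearomatised 4-methyl-4-prenyl cyclohexadienone, and ring system B, an 8-isobutyryl-5,7-dihydroxy-2,2-dimethyl-2H-chromene bonded through its C6. The only stereocenter is C4 of ring A, which is quaternary and stereogenic solely because its ring neighbours C3 and C5 differ in what lies one bond further (C2 with the bridge, C6 with the acyl group). No other stereocenter exists to control it, and in any symmetric trione precursor it disappears. The usual entry, alkylative dearomatisation of a C-methyl acylphloroglucinol, must choose among two ring carbons, three oxygens and two faces of a flat anion. The feature that opens another way is that C3–C4–C5 of ring A is a 2-methyl-2-prenylmalonyl unit and C2–C1–C6 with the isobutyryl carbonyl is a 1,3-diketone, so ring A is a cyclised tetraketide whose malonyl carbon cannot enolise; it can be closed from open-chain pieces by two Claisen condensations, and its absolute configuration reduces to telling the two carboxyl groups of a malonate apart. In ring system B the pyran oxygen must sit on the carbon next to the acylated one, although the parent phloroglucinol offers a second, unchelated oxygen for closure. The prenyl and chromene alkenes are acid-sensitive, retro-Claisen loss of the isobutyryl group would symmetrise ring A and erase C4, the bridge can reopen by retro-Michael reaction under base and heat, and a malonic half-acid loses CO2 on heating.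

## Retrosynthesis

**Bridge.** Target 22 is cut at the bond between the bridge CH2 and C2 of ring A, giving ring A monomer 11 and ring B Mannich base 20. Forward, 20 loses dimethylamine to give ortho-quinone methide 21, which is captured by the enol carbon C2 of 11. This cut is preferred to a three-component union with formaldehyde, which is statistical. Each half has exactly one free nucleophilic carbon, the electrophile is carried by the achiral half, and the chiral half 11 serves as its own proton source. The forward step must leave C4 untouched, which it does.

**Ring system B.** Mannich base 20 comes from chromene diol 19 by aminomethylation at C6. The pyran ring of 19 is cut at O1–C2 and C4–C4a, leading back to silyl ether 15 and 3-methylbut-2-enal 16. Condensation gives dienone 17, an ortho-quinone methide, whose oxa-6π closure forms silyl chromene 18. The silyl group on the para oxygen leaves only an ortho oxygen for ring closure, which fixes the acyl group at C8. Silyl ether 15 comes from phloroisobutyrophenone 14, made from phloroglucinol 12 and 2-methylpropanoyl chloride 13.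

**Ring A (key disconnection).** Monomer 11 is cut at C2–C3 and C5–C6. This gives malonic half-acid 7, carrying the stereocenter, and 5-methylhexane-2,4-dione 8, which supplies C2, C1, C6 and the whole isobutyryl group. Forward, acyl chloride 9 acylates the terminal carbon of the dianion of 8 to give triketo ester 10, which closes by Claisen condensation onto the remaining ester. Against cutting at C4 (alkylation of an aromatic ring), this places the acyl group and the free C2–H by construction and removes all C/O and site selectivity questions. The precursors are two acyclic compounds, one of them commercial. The forward reaction must make the acyl chloride react before the ester, since that order alone decides which enantiomer of ring A forms.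

**Stereocenter.** Half-acid 7 comes from mixed malonate 5 by removal of the tert-butyl group through silyl ester 6. Malonate 5 is cut at the C–prenyl bond to racemic, enolisable malonate 3 and prenyl bromide 4, joined by asymmetric phase-transfer alkylation. The two esters serve twice: their size difference lets the catalyst distinguish the enolate faces, and their different lability later marks which carbonyl becomes C3 and which C5. Malonate 3 comes from half-ester 2 and 2,2-diphenylethanol, and 2 from 5-methyl Meldrum's acid 1.

## Roads not taken

Alternative 1: The most obvious cut is the C4–prenyl bond of ring A. 2,4,6-Trihydroxy-3-methylisobutyrophenone A1 would be C-prenylated with 4 under base to give 11 in one step. An asymmetric version would use a chiral phase-transfer catalyst, or zerovalent palladium with a chiral diphosphine and a prenyl carbonate. The ambident anion of A1 reacts at the methylated carbon, at the free carbon and at oxygen, and then again. The catalyst would have to distinguish the faces of a flat anion whose two sides differ only at the distant acyl group, and close precedent for high selectivity with a prenyl electrophile on this class is lacking. The chosen plan sets the stereocenter on a substrate class known to respond well and obtains regiochemistry by construction.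

Alternative 2: A dearomative aromatic Claisen rearrangement with 1,3-chirality transfer. Aryl (R)-but-3-en-2-yl ether A2 (other two oxygens as methoxymethyl ethers) would rearrange through a chair transition state to crotyl dienone A3. Cross-metathesis with 2-methyl-2-butene (second-generation Grubbs catalyst) and acetal removal would then give 11. The ether must be placed on the hindered, chelated oxygen between the methyl- and acyl-bearing carbons. Dienone A3 has a free para C–H to which the allyl group can migrate by Cope rearrangement and aromatise irreversibly. The minor chair with axial methyl delivers the opposite face, so selectivity is capped by the E/Z ratio. Protection, metathesis and deprotection add three steps.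

Alternative 3: Late desymmetrisation. Prochiral 2-methyl-2-prenylcyclohexane-1,3,5-trione A4 would add through one of its two enantiotopic CH2 groups to quinone methide 21 under a chiral Brønsted acid or bifunctional catalyst, followed by C-isobutyrylation of the other CH2 group. The catalyst would have to read methyl against prenyl at a carbon two bonds from the reacting centre, for which there is no precedent. Double alkylation and O-acylation would also compete. The chosen plan uses the same hidden symmetry but resolves it by chemical difference (acyl chloride against ester) and not by catalyst recognition.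

Key step: step 5

## Route

Step 1
Reactants: 1 2,2,5-trimethyl-1,3-dioxane-4,6-dione (5-methyl Meldrum's acid)
Product: 2 3-tert-butoxy-2-methyl-3-oxopropanoic acid (racemic)
Conditions: t-BuOH, 82 °C
Reagents that add atoms: tert-butanol, CC(C)(C)O
Why: Alcoholysis of the cyclic acylal opens the dioxanedione with loss of acetone and should give the malonic half-ester directly, as is usual for Meldrum's acids.

Step 2
Reactants: 2 3-tert-butoxy-2-methyl-3-oxopropanoic acid
Product: 3 1-tert-butyl 3-(2,2-diphenylethyl) 2-methylpropanedioate (racemic)
Conditions: 2,2-diphenylethanol, DCC, DMAP (cat.), CH2Cl2, 0 to 23 °C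
Reagents that add atoms: 2,2-diphenylethanol, OCC(c1ccccc1)c1ccccc1
Why: Steglich esterification of a primary alcohol; the α-stereocenter is enolisable and irrelevant at this stage.

Step 3
Reactants: 3 1-tert-butyl 3-(2,2-diphenylethyl) 2-methylpropanedioate; 4 1-bromo-3-methylbut-2-ene (prenyl bromide)
Product: 5 1-tert-butyl 3-(2,2-diphenylethyl) (2R)-2-methyl-2-(3-methylbut-2-en-1-yl)propanedioate
Conditions: (R,R)-3,4,5-trifluorophenyl-NAS bromide (C2-symmetric spiro bis(binaphthyl)ammonium salt, 5 mol %), 50% aq. KOH, toluene, −40 °C
Reagents that add atoms: none
Why: Asymmetric phase-transfer alkylation; the chiral ammonium enolate ion pair, whose faces are distinguished by the tert-butyl and diphenylethyl esters, is alkylated at the primary carbon of the allylic bromide, and tert-butyl 2,2-diphenylethyl α-methylmalonates are an established substrate class for this catalyst with allylic and benzylic bromides. The new quaternary stereocenter is set by the catalyst.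

Step 4
Reactants: 5 1-tert-butyl 3-(2,2-diphenylethyl) (2R)-2-methyl-2-(3-methylbut-2-en-1-yl)propanedioate
Product: 7 (2S)-3-(2,2-diphenylethoxy)-2-methyl-2-(3-methylbut-2-en-1-yl)-3-oxopropanoic acid, via trimethylsilyl ester 6 (not isolated)
Conditions: Me3SiOTf, 2,6-lutidine, CH2Cl2, 0 °C; aq. NaH2PO4 work-up
Reagents that add atoms: none
Why: Silyl triflate activation of the tert-butyl ester releases isobutene and gives the silyl ester, hydrolysed on work-up; the lutidine buffer keeps free acid away from the prenyl alkene and the primary ester is untouched. The descriptor changes from R to S only through the priority rules.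

Step 5
Reactants: 7 (2S)-3-(2,2-diphenylethoxy)-2-methyl-2-(3-methylbut-2-en-1-yl)-3-oxopropanoic acid; 8 5-methylhexane-2,4-dione
Product: 11 (4S)-3,5-dihydroxy-4-methyl-4-(3-methylbut-2-en-1-yl)-2-(2-methylpropanoyl)cyclohexa-2,5-dien-1-one (ring A monomer), via acyl chloride 9 (not isolated), via triketo ester 10 (not isolated)
Conditions: 7, 1-chloro-N,N,2-trimethylprop-1-en-1-amine, CH2Cl2, 0 to 23 °C, concentrate; add to 8 (2.2 equiv)/LiN(i-Pr)2 (4.4 equiv), THF, −78 °C; then 23 to 50 °C; cold dilute HCl to pH 3
Reagents that add atoms: none
Why: Acid 7 is converted under neutral conditions into acyl chloride 9, which the 1,3-dianion of 8 attacks through its terminal CH2 carbon, the more basic and less hindered site; this forms the C2–C3 bond of ring A and, after proton transfer to excess dianion, the dianion of triketo ester 10. On warming, the carbon flanked by the isobutyryl carbonyl and the neighbouring ketone attacks the ester carbonyl in a 6-(enolexo)-exo-trig Claisen (Dieckmann-type) closure that forms the C5–C6 bond and expels 2,2-diphenylethoxide; deprotonation of the β-triketone makes it irreversible. The closest known reaction types are terminal acylation of β-diketone dianions and base-induced Claisen cyclisation of 3,5,7-triketo esters to acylphloroglucinols; here the ester-bearing carbon is quaternary, so the product remains a cyclohexadienone. No stereocenter is formed: C4 comes unchanged from 7, cannot enolise, and its ring descriptor is fixed only by chemoselectivity, the former acid carbon becoming C3 (next to the free C2–H) and the ester carbon C5 (next to acylated C6). The step needs terminal over central attack of the dianion (secured by its charge distribution), acyl chloride over ester in the first bond formation (reactivity gap), and C- over O-acylation in the closure (an enol lactone is reopened by alkoxide, the triketonate is the sink). No aldol alternative exists because the quaternary carbon carries no proton. Retro-Claisen loss of the isobutyryl group, the only event that could symmetrise ring A, is avoided by keeping the product as its dianion and working up cold.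

Step 6
Reactants: 12 benzene-1,3,5-triol (phloroglucinol); 13 2-methylpropanoyl chloride
Product: 14 2-methyl-1-(2,4,6-trihydroxyphenyl)propan-1-one
Conditions: AlCl3 (4 equiv), PhNO2/CH2Cl2, 0 to 45 °C; ice/HCl
Reagents that add atoms: none
Why: Friedel–Crafts C-acylation of phloroglucinol; the first acyl group deactivates the ring against a second.

Step 7
Reactants: 14 2-methyl-1-(2,4,6-trihydroxyphenyl)propan-1-one
Product: 15 1-[2,6-dihydroxy-4-(triisopropylsilyloxy)phenyl]-2-methylpropan-1-one
Conditions: i-Pr3SiCl (1.05 equiv), imidazole, DMF, 0 °C
Reagents that add atoms: chlorotriisopropylsilane, CC(C)[Si](Cl)(C(C)C)C(C)C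
Why: The para hydroxyl is the most acidic and the only one not hydrogen-bonded to the ketone, so one equivalent of silyl chloride should react there selectively.

Step 8
Reactants: 15 1-[2,6-dihydroxy-4-(triisopropylsilyloxy)phenyl]-2-methylpropan-1-one; 16 3-methylbut-2-enal
Product: 19 1-(5,7-dihydroxy-2,2-dimethyl-2H-chromen-8-yl)-2-methylpropan-1-one, via dienone 17 (not isolated), via silyl chromene 18 (not isolated)
Conditions: 16 (1.2 equiv), ethylenediammonium diacetate (10 mol %), toluene, 110 °C; then Bu4NF, AcOH, THF, 0 °C
Reagents that add atoms: none
Why: Iminium-mediated Knoevenagel-type condensation at a free ring carbon gives ortho-quinone methide 17, whose oxa-6π electrocyclisation closes the pyran ring; with the para oxygen silylated only an ortho oxygen can close, which places the acyl group at C8. Buffered fluoride then removes the silyl group.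

Step 9
Reactants: 19 1-(5,7-dihydroxy-2,2-dimethyl-2H-chromen-8-yl)-2-methylpropan-1-one
Product: 20 1-{6-[(dimethylamino)methyl]-5,7-dihydroxy-2,2-dimethyl-2H-chromen-8-yl}-2-methylpropan-1-one
Conditions: CH2=NMe2+ I− (1.0 equiv), Et3N, CH2Cl2, 0 to 23 °C
Reagents that add atoms: N,N-dimethylmethyleneiminium iodide, C=[N+](C)C.[I-]
Why: Mannich aminomethylation at C6, the only free ring carbon and the one flanked by two hydroxyl groups.

Step 10
Reactants: 11 (4S)-3,5-dihydroxy-4-methyl-4-(3-methylbut-2-en-1-yl)-2-(2-methylpropanoyl)cyclohexa-2,5-dien-1-one; 20 1-{6-[(dimethylamino)methyl]-5,7-dihydroxy-2,2-dimethyl-2H-chromen-8-yl}-2-methylpropan-1-one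
Product: 22 (4S)-2-{[5,7-dihydroxy-2,2-dimethyl-8-(2-methylpropanoyl)-2H-chromen-6-yl]methyl}-3,5-dihydroxy-4-methyl-4-(3-methylbut-2-en-1-yl)-6-(2-methylpropanoyl)cyclohexa-2,5-dien-1-one (target), via quinone methide 21 (not isolated)
Conditions: 20 (1.2 equiv), 1,4-dioxane, 80 °C, Ar
Reagents that add atoms: none
Why: The acidic triketone 11 protonates the amine of 20, the ammonium phenol loses dimethylamine to give ortho-quinone methide 21, and the triketone enolate adds through C2 of ring A in a conjugate addition that rearomatises ring B (the Mannich-base method for unsymmetrical methylene-bis-phloroglucinols). C4 is not involved and keeps its configuration.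

## Compound list

1 | 2,2,5-trimethyl-1,3-dioxane-4,6-dione | CC1C(=O)OC(C)(C)OC1=O | starting material
2 | 3-tert-butoxy-2-methyl-3-oxopropanoic acid (racemic) | CC(C(=O)O)C(=O)OC(C)(C)C | intermediate
3 | 1-tert-butyl 3-(2,2-diphenylethyl) 2-methylpropanedioate (racemic) | CC(C(=O)OCC(c1ccccc1)c1ccccc1)C(=O)OC(C)(C)C | intermediate
4 | 1-bromo-3-methylbut-2-ene | CC(C)=CCBr | starting material
5 | 1-tert-butyl 3-(2,2-diphenylethyl) (2R)-2-methyl-2-(3-methylbut-2-en-1-yl)propanedioate | CC(C)=CC[C@](C)(C(=O)OCC(c1ccccc1)c1ccccc1)C(=O)OC(C)(C)C | intermediate
6 | 2,2-diphenylethyl trimethylsilyl (2R)-2-methyl-2-(3-methylbut-2-en-1-yl)propanedioate | CC(C)=CC[C@](C)(C(=O)OCC(c1ccccc1)c1ccccc1)C(=O)O[Si](C)(C)C | intermediate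
7 | (2S)-3-(2,2-diphenylethoxy)-2-methyl-2-(3-methylbut-2-en-1-yl)-3-oxopropanoic acid | CC(C)=CC[C@](C)(C(=O)OCC(c1ccccc1)c1ccccc1)C(=O)O | intermediate
8 | 5-methylhexane-2,4-dione | CC(=O)CC(=O)C(C)C | starting material
9 | 2,2-diphenylethyl (2R)-3-chloro-2-methyl-2-(3-methylbut-2-en-1-yl)-3-oxopropanoate | CC(C)=CC[C@](C)(C(=O)OCC(c1ccccc1)c1ccccc1)C(Cl)=O | intermediate
10 | 2,2-diphenylethyl (2S)-2,8-dimethyl-2-(3-methylbut-2-en-1-yl)-3,5,7-trioxononanoate | CC(C)=CC[C@](C)(C(=O)OCC(c1ccccc1)c1ccccc1)C(=O)CC(=O)CC(=O)C(C)C | intermediate
11 | (4S)-3,5-dihydroxy-4-methyl-4-(3-methylbut-2-en-1-yl)-2-(2-methylpropanoyl)cyclohexa-2,5-dien-1-one | CC(C)=CC[C@@]1(C)C(O)=CC(=O)C(C(=O)C(C)C)=C1O | intermediate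
12 | benzene-1,3,5-triol | Oc1cc(O)cc(O)c1 | starting material
13 | 2-methylpropanoyl chloride | CC(C)C(Cl)=O | starting material
14 | 2-methyl-1-(2,4,6-trihydroxyphenyl)propan-1-one | CC(C)C(=O)c1c(O)cc(O)cc1O | intermediate
15 | 1-[2,6-dihydroxy-4-(triisopropylsilyloxy)phenyl]-2-methylpropan-1-one | CC(C)C(=O)c1c(O)cc(O[Si](C(C)C)(C(C)C)C(C)C)cc1O | intermediate
16 | 3-methylbut-2-enal | CC(C)=CC=O | starting material
17 | 3-hydroxy-6-(3-methylbut-2-en-1-ylidene)-2-(2-methylpropanoyl)-5-(triisopropylsilyloxy)cyclohexa-2,4-dien-1-one | CC(C)C(=O)C1=C(O)C=C(O[Si](C(C)C)(C(C)C)C(C)C)C(=CC=C(C)C)C1=O | intermediate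
18 | 1-[7-hydroxy-2,2-dimethyl-5-(triisopropylsilyloxy)-2H-chromen-8-yl]-2-methylpropan-1-one | CC(C)C(=O)c1c(O)cc(O[Si](C(C)C)(C(C)C)C(C)C)c2C=CC(C)(C)Oc12 | intermediate
19 | 1-(5,7-dihydroxy-2,2-dimethyl-2H-chromen-8-yl)-2-methylpropan-1-one | CC(C)C(=O)c1c(O)cc(O)c2C=CC(C)(C)Oc12 | intermediate
20 | 1-{6-[(dimethylamino)methyl]-5,7-dihydroxy-2,2-dimethyl-2H-chromen-8-yl}-2-methylpropan-1-one | CC(C)C(=O)c1c(O)c(CN(C)C)c(O)c2C=CC(C)(C)Oc12 | intermediate
21 | 5-hydroxy-2,2-dimethyl-6-methylidene-8-(2-methylpropanoyl)-2H-chromen-7(6H)-one | CC(C)C(=O)C1=C2OC(C)(C)C=CC2=C(O)C(=C)C1=O | intermediate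
22 | (4S)-2-{[5,7-dihydroxy-2,2-dimethyl-8-(2-methylpropanoyl)-2H-chromen-6-yl]methyl}-3,5-dihydroxy-4-methyl-4-(3-methylbut-2-en-1-yl)-6-(2-methylpropanoyl)cyclohexa-2,5-dien-1-one | CC(C)=CC[C@@]1(C)C(O)=C(Cc2c(O)c3c(c(C(=O)C(C)C)c2O)OC(C)(C)C=C3)C(=O)C(C(=O)C(C)C)=C1O | target

## Step count and risk

Total: 10 steps. Longest linear sequence: 6 steps (steps 1 to 5, then step 10); the ring B branch is steps 6 to 9.

**Step 5 (key step).** Closure onto the hindered ester beside the quaternary carbon may be slow, which would allow O-acylation to an enol lactone, double acylation of the dianion, or retro-Claisen loss of the isobutyryl group on prolonged heating. The fallback inverts the order of the two bond formations. It sets out from 5: saponification of the diphenylethyl ester (1 M KOH, MeOH, tert-butyl ester untouched) gives (2R)-3-tert-butoxy-2-methyl-2-(3-methylbut-2-en-1-yl)-3-oxopropanoic acid F1. 1-Chloro-N,N,2-trimethylprop-1-en-1-amine gives its acyl chloride F2. Soft-enolate C-acylation of 8 at its central carbon (MgCl2, pyridine, CH2Cl2) gives the triacylmethane tert-butyl (2R)-4-acetyl-2,6-dimethyl-2-(3-methylbut-2-en-1-yl)-3,5-dioxoheptanoate F3. LiN(i-Pr)2 (2.2 equiv, THF, −78 to 23 °C) then forms the methyl ketone enolate, which closes onto the tert-butyl ester in a Dieckmann condensation and returns to the route at 11. Because the former diphenylethyl ester carbon now becomes C5 and the tert-butyl ester carbon C3, the same enantiomer of 11 results from the same malonate.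

**Step 3.** Background alkylation at the interface with the reactive prenyl bromide may erode selectivity, the sense of induction may be opposite, and the primary ester may be saponified by 50% KOH. The fallback is resolution. It sets out from 3: alkylation with 4 under Bu4NBr catalysis gives the racemic malonate F4, and tert-butyl removal as in step 4 gives the racemic half-acid F5. Crystallisation with 1-phenylethylamine (as a single enantiomer, whichever gives the less soluble salt of the wanted acid) gives the diastereomerically pure salt F6, and acidification returns to the route at 7.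

**Step 4.** Ionisation or protonation of the prenyl alkene during tert-butyl removal may lead to lactonisation onto the freed carboxyl group. The fallback uses an acid-stable allyl surrogate. It sets out from 3: alkylation with allyl bromide under the conditions of step 3 gives 1-tert-butyl 3-(2,2-diphenylethyl) (2R)-2-allyl-2-methylpropanedioate F7. CF3CO2H in CH2Cl2 removes the tert-butyl group without touching the terminal alkene and gives the allyl half-acid F8. Cross-metathesis with 2-methyl-2-butene (second-generation Grubbs catalyst, CH2Cl2, 40 °C) returns to the route at 7.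

**Step 8.** A second annulation may occur at the remaining ring carbon, the silyl group may be lost before ring closure (which would open the way to closure on the para oxygen), and the enal may oligomerise. The fallback builds the chromene by a sigmatropic route. It sets out from 15: O-alkylation of one of the two equivalent ortho hydroxyls with 2-methylbut-3-yn-2-yl trifluoroacetate (CuCl2 cat., DBU, MeCN, 0 °C) gives the aryl 1,1-dimethylpropargyl ether F9. Heating (xylene, 140 °C) brings about propargyl Claisen rearrangement, 1,5-hydrogen shift and oxa-6π closure and returns to the route at 18, which is desilylated as in step 8.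

**Step 10.** The bridge may reopen by retro-Michael reaction under amine and heat, exchanging halves and forming symmetrical dimers; amine loss from the chelated Mannich base may be sluggish; the chromene may ring-open thermally. The fallback reverses the polarity of the union. It sets out from 11: aminomethylation at C2 of ring A with N,N-dimethylmethyleneiminium iodide gives the ring A Mannich base F10. Warming F10 with 19 (1,4-dioxane, 60 °C) releases the 2-methylidene triketone, which is attacked by C6 of 19 in a Friedel–Crafts-type conjugate addition and returns to the route at 22.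

## Further compounds

F1 | step 5 | (2R)-3-tert-butoxy-2-methyl-2-(3-methylbut-2-en-1-yl)-3-oxopropanoic acid | CC(C)=CC[C@](C)(C(=O)O)C(=O)OC(C)(C)C
F2 | step 5 | tert-butyl (2S)-3-chloro-2-methyl-2-(3-methylbut-2-en-1-yl)-3-oxopropanoate | CC(C)=CC[C@](C)(C(Cl)=O)C(=O)OC(C)(C)C
F3 | step 5 | tert-butyl (2R)-4-acetyl-2,6-dimethyl-2-(3-methylbut-2-en-1-yl)-3,5-dioxoheptanoate | CC(C)=CC[C@](C)(C(=O)C(C(C)=O)C(=O)C(C)C)C(=O)OC(C)(C)C
F4 | step 3 | 1-tert-butyl 3-(2,2-diphenylethyl) 2-methyl-2-(3-methylbut-2-en-1-yl)propanedioate (racemic) | CC(C)=CCC(C)(C(=O)OCC(c1ccccc1)c1ccccc1)C(=O)OC(C)(C)C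
F5 | step 3 | 3-(2,2-diphenylethoxy)-2-methyl-2-(3-methylbut-2-en-1-yl)-3-oxopropanoic acid (racemic) | CC(C)=CCC(C)(C(=O)OCC(c1ccccc1)c1ccccc1)C(=O)O
F6 | step 3 | 1-phenylethylammonium (2S)-3-(2,2-diphenylethoxy)-2-methyl-2-(3-methylbut-2-en-1-yl)-3-oxopropanoate (cation drawn without its configuration) | CC(C)=CC[C@](C)(C(=O)OCC(c1ccccc1)c1ccccc1)C(=O)[O-].CC([NH3+])c1ccccc1
F7 | step 4 | 1-tert-butyl 3-(2,2-diphenylethyl) (2R)-2-methyl-2-(prop-2-en-1-yl)propanedioate | C=CC[C@](C)(C(=O)OCC(c1ccccc1)c1ccccc1)C(=O)OC(C)(C)C
F8 | step 4 | (2S)-3-(2,2-diphenylethoxy)-2-methyl-3-oxo-2-(prop-2-en-1-yl)propanoic acid | C=CC[C@](C)(C(=O)OCC(c1ccccc1)c1ccccc1)C(=O)O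
F9 | step 8 | 1-[2-hydroxy-6-(2-methylbut-3-yn-2-yloxy)-4-(triisopropylsilyloxy)phenyl]-2-methylpropan-1-one | CC(C)C(=O)c1c(O)cc(O[Si](C(C)C)(C(C)C)C(C)C)cc1OC(C)(C)C#C
F10 | step 10 | (4S)-2-[(dimethylamino)methyl]-3,5-dihydroxy-4-methyl-4-(3-methylbut-2-en-1-yl)-6-(2-methylpropanoyl)cyclohexa-2,5-dien-1-one | CC(C)=CC[C@@]1(C)C(O)=C(CN(C)C)C(=O)C(C(=O)C(C)C)=C1O
A1 | alternative 1 | 2-methyl-1-(2,4,6-trihydroxy-3-methylphenyl)propan-1-one | CC(C)C(=O)c1c(O)cc(O)c(C)c1O
A2 | alternative 2 | 1-{2-[(2R)-but-3-en-2-yloxy]-4,6-bis(methoxymethoxy)-3-methylphenyl}-2-methylpropan-1-one | CC(C)C(=O)c1c(O[C@H](C)C=C)c(C)c(OCOC)cc1OCOC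
A3 | alternative 2 | (6S)-6-[(2E)-but-2-en-1-yl]-3,5-bis(methoxymethoxy)-6-methyl-2-(2-methylpropanoyl)cyclohexa-2,4-dien-1-one | C/C=C/C[C@]1(C)C(=O)C(C(=O)C(C)C)=C(OCOC)C=C1OCOC
A4 | alternative 3 | 2-methyl-2-(3-methylbut-2-en-1-yl)cyclohexane-1,3,5-trione | CC(C)=CCC1(C)C(=O)CC(=O)CC1=O
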